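The synthesis rests on cutting ring C (O1, C2, C3, C4, C4a, C8a) between C3 and C4. A five-membered benzofuran-3(2H)-one is built first, in which C2 already carries O1, the B-ring aryl and an iodomethyl group. A Dowd–Beckwith radical 1,2-acyl shift then inserts that CH2 between C2 and the aryl ketone and gives the chromanone in one operation. It exploits that C2 is benzylic and bound to O1, so the rearranged radical is stabilised, and that C4 is an aryl ketone that accepts the radical. The precursor comes from a lavandulylated salicylamide and a B-ring benzyl alcohol. C2 is fixed afterwards by a transfer-hydrogenation resolution; the side-chain centre comes from (R)-lavandulol.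

Key step: step 13

Remark: (R)-(−)-lavandulol is assumed to be purchasable in enantiopure form; its stereocentre has the spatial arrangement of the target side chain (the descriptor becomes S once the CH2 is bound to the arene, by a priority change only).

Step 1
Reactants: 1 (R)-lavandulol
Product: 2 (R)-lavandulyl iodide
Conditions: PPh3, I2, imidazole, CH2Cl2, 0 °C → rt
Reagents that add atoms: iodine, II
Why: Appel-type iodination converts the primary alcohol by SN2 at C1, so the adjacent stereocentre is not touched and keeps the configuration of the chiral-pool alcohol.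

Step 2
Reactants: 3 phloroglucinol
Product: 4 5-{[tri(propan-2-yl)silyl]oxy}benzene-1,3-diol
Conditions: TIPSCl (1 equiv), imidazole, DMF, 0 °C → rt; 3 in threefold excess
Reagents that add atoms: chlorotri(propan-2-yl)silane, CC(C)[Si](Cl)(C(C)C)C(C)C
Why: Statistical monosilylation of the symmetrical triol marks the oxygen that becomes O1 with a bulky, non-coordinating group that later keeps lithium away from its ortho positions.

Step 3
Reactants: 4 5-{[tri(propan-2-yl)silyl]oxy}benzene-1,3-diol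
Product: 5 [3,5-bis(methoxymethoxy)phenoxy]tri(propan-2-yl)silane
Conditions: MOMCl, iPr2NEt, CH2Cl2, 0 °C → rt
Reagents that add atoms: chloromethyl methyl ether, COCCl
Why: O-alkylation of both phenols with MOMCl installs two ortho-directing groups that withstand organolithium, radical and hydride conditions.

Step 4
Reactants: 5 [3,5-bis(methoxymethoxy)phenoxy]tri(propan-2-yl)silane; 2 (R)-lavandulyl iodide
Product: 7 {3,5-bis(methoxymethoxy)-4-[(2S)-5-methyl-2-(prop-1-en-2-yl)hex-4-en-1-yl]phenoxy}tri(propan-2-yl)silane, via aryllithium 6 (not isolated)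
Conditions: n-BuLi, THF, 0 °C; then CuI (10 mol%), 2, −30 °C → rt
Reagents that add atoms: none
Why: Directed ortho-metalation should occur only at the C–H flanked by both OMOM groups, and copper-catalysed SN2 alkylation with the primary iodide forms the aryl–CH2 bond without touching the side-chain stereocentre.

Step 5
Reactants: 7 {3,5-bis(methoxymethoxy)-4-[(2S)-5-methyl-2-(prop-1-en-2-yl)hex-4-en-1-yl]phenoxy}tri(propan-2-yl)silane
Product: 9 3,5-bis(methoxymethoxy)-4-[(2S)-5-methyl-2-(prop-1-en-2-yl)hex-4-en-1-yl]phenyl N,N-diethylcarbamate, via ammonium phenolate 8 (not isolated)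
Conditions: TBAF, THF, 0 °C; then Et2NCOCl, rt
Reagents that add atoms: N,N-diethylcarbamoyl chloride, CCN(CC)C(Cl)=O
Why: Fluoride cleaves the aryl silyl ether and the phenolate is O-acylated in the same flask to give the O-aryl carbamate, the directing group for the next metalation.

Step 6
Reactants: 9 3,5-bis(methoxymethoxy)-4-[(2S)-5-methyl-2-(prop-1-en-2-yl)hex-4-en-1-yl]phenyl N,N-diethylcarbamate
Product: 11 N,N-diethyl-2-hydroxy-4,6-bis(methoxymethoxy)-5-[(2S)-5-methyl-2-(prop-1-en-2-yl)hex-4-en-1-yl]benzamide, via ortho-lithiated carbamate 10 (not isolated)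
Conditions: s-BuLi, TMEDA, THF, −78 °C → rt; aq. NH4Cl
Reagents that add atoms: none
Why: Carbamate-directed ortho-lithiation at one of the two equivalent ring positions and anionic ortho-Fries rearrangement (1,3 O→C carbamoyl shift) place the future C4 carbonyl next to the freed phenol that becomes O1, which fixes the side chain at C6 and not C8.

Step 7
Reactants: 12 2,4,6-trihydroxybenzaldehyde
Product: 13 2,4,6-tris(methoxymethoxy)benzaldehyde
Conditions: NaH, MOMCl, DMF, 0 °C → rt
Reagents that add atoms: chloromethyl methyl ether, COCCl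
Why: Exhaustive O-alkylation (NaH is needed for the hydrogen-bonded ortho-hydroxyls) gives the B-ring aldehyde with the same protecting group as ring A.

Step 8
Reactants: 13 2,4,6-tris(methoxymethoxy)benzaldehyde
Product: 14 [2,4,6-tris(methoxymethoxy)phenyl]methanol
Conditions: NaBH4, MeOH, 0 °C
Reagents that add atoms: none
Why: Borohydride reduction of the aldehyde gives the primary benzylic alcohol for the Mitsunobu coupling.

Step 9
Reactants: 11 N,N-diethyl-2-hydroxy-4,6-bis(methoxymethoxy)-5-[(2S)-5-methyl-2-(prop-1-en-2-yl)hex-4-en-1-yl]benzamide; 14 [2,4,6-tris(methoxymethoxy)phenyl]methanol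
Product: 15 N,N-diethyl-2,4-bis(methoxymethoxy)-3-[(2S)-5-methyl-2-(prop-1-en-2-yl)hex-4-en-1-yl]-6-{[2,4,6-tris(methoxymethoxy)phenyl]methoxy}benzamide
Conditions: PPh3, DIAD, THF, 0 °C → rt
Reagents that add atoms: none
Why: Mitsunobu etherification joins the acidic salicylamide phenol with the benzylic alcohol and forms the O1–C2 bond under neutral conditions that avoid the unstable electron-rich benzyl halide.

Step 10
Reactants: 15 N,N-diethyl-2,4-bis(methoxymethoxy)-3-[(2S)-5-methyl-2-(prop-1-en-2-yl)hex-4-en-1-yl]-6-{[2,4,6-tris(methoxymethoxy)phenyl]methoxy}benzamide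
Product: 16 4,6-bis(methoxymethoxy)-5-[(2S)-5-methyl-2-(prop-1-en-2-yl)hex-4-en-1-yl]-2-[2,4,6-tris(methoxymethoxy)phenyl]-1-benzofuran-3(2H)-one (C2 labile)
Conditions: LDA (2.5 equiv), THF, −78 → 0 °C; degassed aq. NH4Cl; used at once
Reagents that add atoms: none
Why: LDA reversibly deprotonates the benzylic α-aryloxy CH2 and the carbanion closes the five-membered ring by 5-exo-trig acyl substitution on the ortho diethylamide (anionic cyclisation, preferred over Wittig rearrangement because the migrating ring is electron-rich); C2 is enolisable and is left uncontrolled.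

Step 11
Reactants: 16 4,6-bis(methoxymethoxy)-5-[(2S)-5-methyl-2-(prop-1-en-2-yl)hex-4-en-1-yl]-2-[2,4,6-tris(methoxymethoxy)phenyl]-1-benzofuran-3(2H)-one
Product: 17 2-(hydroxymethyl)-4,6-bis(methoxymethoxy)-5-[(2S)-5-methyl-2-(prop-1-en-2-yl)hex-4-en-1-yl]-2-[2,4,6-tris(methoxymethoxy)phenyl]-1-benzofuran-3(2H)-one (both C2 epimers)
Conditions: aq. HCHO (37%), Et3N (0.2 equiv), THF, 0 °C, argon
Reagents that add atoms: formaldehyde, C=O
Why: Aldol hydroxymethylation of the strongly enolised ketone builds the fully substituted C2; both configurations form and both are used because this centre becomes planar in step 13.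

Step 12
Reactants: 17 2-(hydroxymethyl)-4,6-bis(methoxymethoxy)-5-[(2S)-5-methyl-2-(prop-1-en-2-yl)hex-4-en-1-yl]-2-[2,4,6-tris(methoxymethoxy)phenyl]-1-benzofuran-3(2H)-one
Product: 18 2-(iodomethyl)-4,6-bis(methoxymethoxy)-5-[(2S)-5-methyl-2-(prop-1-en-2-yl)hex-4-en-1-yl]-2-[2,4,6-tris(methoxymethoxy)phenyl]-1-benzofuran-3(2H)-one (both C2 epimers)
Conditions: PPh3, I2, imidazole, toluene, 70 °C
Reagents that add atoms: iodine, II
Why: Appel-type iodination of the neopentyl-type primary alcohol proceeds without an alkoxide (so no retro-aldol) and gives the radical precursor.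

Step 13
Reactants: 18 2-(iodomethyl)-4,6-bis(methoxymethoxy)-5-[(2S)-5-methyl-2-(prop-1-en-2-yl)hex-4-en-1-yl]-2-[2,4,6-tris(methoxymethoxy)phenyl]-1-benzofuran-3(2H)-one
Product: 21 5,7-bis(methoxymethoxy)-6-[(2S)-5-methyl-2-(prop-1-en-2-yl)hex-4-en-1-yl]-2-[2,4,6-tris(methoxymethoxy)phenyl]-2,3-dihydro-4H-chromen-4-one (both C2 epimers), via primary alkyl radical 19 (not isolated), via ring-expanded C2 radical 20 (not isolated)
Conditions: Bu3SnH (1.3 equiv, syringe pump), AIBN (0.2 equiv), benzene, 80 °C, high dilution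
Reagents that add atoms: none
Why: The stannyl radical abstracts iodine from 18 to give primary radical 19, which adds 3-exo-trig to the aryl-ketone carbon; the cyclopropyloxy radical then fragments at the old C2–C(=O) bond, so the CH2 ends up between the carbonyl (now C4) and C2, and the six-membered ring C emerges from the five-membered ring as tertiary radical 20, which takes hydrogen from Bu3SnH. The closest known reaction type is the Dowd–Beckwith ring expansion of α-halomethyl cyclic ketones (radical 1,2-acyl shift), driven here by stabilisation of 20 by O1 and the B-ring aryl in place of the usual ester. The only ring closure is the transient 3-exo-trig step; the ring grows by cleavage of the internal bond of the bicyclic alkoxy radical. C2 is the only new stereocentre and forms by hydrogen transfer to a planar radical without control, so both epimers of 18 converge on one radical and 21 is expected as a mixture of C2 epimers, of which the S member is selected in step 14. The acyl shift must beat direct reduction of 19, a 1,2-shift of the B-ring aryl and loss of the O1 aryloxy radical; slow stannane addition keeps its concentration low, and the nucleophilic primary radical should prefer the electron-poor carbonyl carbon over the ipso carbon of the electron-rich trialkoxyphenyl ring.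

Step 14
Reactants: 21 5,7-bis(methoxymethoxy)-6-[(2S)-5-methyl-2-(prop-1-en-2-yl)hex-4-en-1-yl]-2-[2,4,6-tris(methoxymethoxy)phenyl]-2,3-dihydro-4H-chromen-4-one (both C2 epimers)
Product: 22 (2S)-5,7-bis(methoxymethoxy)-6-[(2S)-5-methyl-2-(prop-1-en-2-yl)hex-4-en-1-yl]-2-[2,4,6-tris(methoxymethoxy)phenyl]-2,3-dihydro-4H-chromen-4-one
Conditions: [Cp*RhCl((R,R)-TsDPEN)] (1 mol%), HCO2H/Et3N (5:2), EtOAc, rt, stopped near 55% conversion; chromatography
Reagents that add atoms: none
Why: Kinetic resolution by asymmetric transfer hydrogenation: the (R,R)-catalyst should reduce the (2R)-epimer fast to the cis-(2R,4R)-flavan-4-ol, whereas the (2S)-epimer is the mismatched substrate and is recovered, so C2 is obtained as S from at most half of 21; the non-basic medium avoids ring opening to the chalcone.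

Step 15
Reactants: 22 (2S)-5,7-bis(methoxymethoxy)-6-[(2S)-5-methyl-2-(prop-1-en-2-yl)hex-4-en-1-yl]-2-[2,4,6-tris(methoxymethoxy)phenyl]-2,3-dihydro-4H-chromen-4-one
Product: 23 (2S)-5,7-dihydroxy-6-[(2S)-5-methyl-2-(prop-1-en-2-yl)hex-4-en-1-yl]-2-(2,4,6-trihydroxyphenyl)-2,3-dihydro-4H-chromen-4-one
Conditions: aq. HCl (3 M)/MeOH (1:10), 40 °C, monitored; cold NaHCO3 work-up
Reagents that add atoms: none
Why: Acid-catalysed transacetalisation to methanol removes all five MOM groups; dilute acid at moderate temperature is chosen to avoid cyclisation of the 5- or 7-hydroxyl onto the side-chain alkenes and ionisation of the C2–O1 bond, so both stereocentres should be kept.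

Compound list
1 | (R)-lavandulol, (2R)-5-methyl-2-(prop-1-en-2-yl)hex-4-en-1-ol | C=C(C)[C@@H](CC=C(C)C)CO | starting material
2 | (R)-lavandulyl iodide, (3R)-3-(iodomethyl)-2,6-dimethylhepta-1,5-diene | C=C(C)[C@@H](CC=C(C)C)CI | intermediate
3 | phloroglucinol, benzene-1,3,5-triol | Oc1cc(O)cc(O)c1 | starting material
4 | 5-{[tri(propan-2-yl)silyl]oxy}benzene-1,3-diol | CC(C)[Si](Oc1cc(O)cc(O)c1)(C(C)C)C(C)C | intermediate
5 | [3,5-bis(methoxymethoxy)phenoxy]tri(propan-2-yl)silane | COCOc1cc(OCOC)cc(O[Si](C(C)C)(C(C)C)C(C)C)c1 | intermediate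
6 | [4-lithio-3,5-bis(methoxymethoxy)phenoxy]tri(propan-2-yl)silane (aryllithium) | [Li]c1c(OCOC)cc(O[Si](C(C)C)(C(C)C)C(C)C)cc1OCOC | intermediate
7 | {3,5-bis(methoxymethoxy)-4-[(2S)-5-methyl-2-(prop-1-en-2-yl)hex-4-en-1-yl]phenoxy}tri(propan-2-yl)silane | C=C(C)[C@@H](CC=C(C)C)Cc1c(OCOC)cc(O[Si](C(C)C)(C(C)C)C(C)C)cc1OCOC | intermediate
8 | tetrabutylammonium 3,5-bis(methoxymethoxy)-4-[(2S)-5-methyl-2-(prop-1-en-2-yl)hex-4-en-1-yl]phenolate | C=C(C)[C@@H](CC=C(C)C)Cc1c(OCOC)cc([O-])cc1OCOC.CCCC[N+](CCCC)(CCCC)CCCC | intermediate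
9 | 3,5-bis(methoxymethoxy)-4-[(2S)-5-methyl-2-(prop-1-en-2-yl)hex-4-en-1-yl]phenyl N,N-diethylcarbamate | C=C(C)[C@@H](CC=C(C)C)Cc1c(OCOC)cc(OC(=O)N(CC)CC)cc1OCOC | intermediate
10 | 2-lithio derivative of carbamate 9 | C=C(C)[C@@H](CC=C(C)C)Cc1c(OCOC)cc(OC(=O)N(CC)CC)c([Li])c1OCOC | intermediate
11 | N,N-diethyl-2-hydroxy-4,6-bis(methoxymethoxy)-5-[(2S)-5-methyl-2-(prop-1-en-2-yl)hex-4-en-1-yl]benzamide | C=C(C)[C@@H](CC=C(C)C)Cc1c(OCOC)cc(O)c(C(=O)N(CC)CC)c1OCOC | intermediate
12 | 2,4,6-trihydroxybenzaldehyde | O=Cc1c(O)cc(O)cc1O | starting material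
13 | 2,4,6-tris(methoxymethoxy)benzaldehyde | COCOc1cc(OCOC)c(C=O)c(OCOC)c1 | intermediate
14 | [2,4,6-tris(methoxymethoxy)phenyl]methanol | COCOc1cc(OCOC)c(CO)c(OCOC)c1 | intermediate
15 | N,N-diethyl-2,4-bis(methoxymethoxy)-3-[(2S)-5-methyl-2-(prop-1-en-2-yl)hex-4-en-1-yl]-6-{[2,4,6-tris(methoxymethoxy)phenyl]methoxy}benzamide | C=C(C)[C@@H](CC=C(C)C)Cc1c(OCOC)cc(OCc2c(OCOC)cc(OCOC)cc2OCOC)c(C(=O)N(CC)CC)c1OCOC | intermediate
16 | 4,6-bis(methoxymethoxy)-5-[(2S)-5-methyl-2-(prop-1-en-2-yl)hex-4-en-1-yl]-2-[2,4,6-tris(methoxymethoxy)phenyl]-1-benzofuran-3(2H)-one, C2 configurationally labile | C=C(C)[C@@H](CC=C(C)C)Cc1c(OCOC)cc2c(c1OCOC)C(=O)C(c1c(OCOC)cc(OCOC)cc1OCOC)O2 | intermediate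
17 | 2-(hydroxymethyl) derivative of 16, both C2 epimers | C=C(C)[C@@H](CC=C(C)C)Cc1c(OCOC)cc2c(c1OCOC)C(=O)C(CO)(c1c(OCOC)cc(OCOC)cc1OCOC)O2 | intermediate
18 | 2-(iodomethyl) derivative of 16, both C2 epimers | C=C(C)[C@@H](CC=C(C)C)Cc1c(OCOC)cc2c(c1OCOC)C(=O)C(CI)(c1c(OCOC)cc(OCOC)cc1OCOC)O2 | intermediate
19 | primary alkyl radical from 18 (CH2 radical on C2 of the benzofuranone) | C=C(C)[C@@H](CC=C(C)C)Cc1c(OCOC)cc2c(c1OCOC)C(=O)C([CH2])(c1c(OCOC)cc(OCOC)cc1OCOC)O2 | intermediate
20 | ring-expanded 4-oxochroman-2-yl radical (radical at C2) | C=C(C)[C@@H](CC=C(C)C)Cc1c(OCOC)cc2c(c1OCOC)C(=O)C[C](c1c(OCOC)cc(OCOC)cc1OCOC)O2 | intermediate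
21 | 5,7-bis(methoxymethoxy)-6-[(2S)-5-methyl-2-(prop-1-en-2-yl)hex-4-en-1-yl]-2-[2,4,6-tris(methoxymethoxy)phenyl]-2,3-dihydro-4H-chromen-4-one, both C2 epimers | C=C(C)[C@@H](CC=C(C)C)Cc1c(OCOC)cc2c(c1OCOC)C(=O)CC(c1c(OCOC)cc(OCOC)cc1OCOC)O2 | intermediate
22 | (2S)-5,7-bis(methoxymethoxy)-6-[(2S)-5-methyl-2-(prop-1-en-2-yl)hex-4-en-1-yl]-2-[2,4,6-tris(methoxymethoxy)phenyl]-2,3-dihydro-4H-chromen-4-one | C=C(C)[C@@H](CC=C(C)C)Cc1c(OCOC)cc2c(c1OCOC)C(=O)C[C@@H](c1c(OCOC)cc(OCOC)cc1OCOC)O2 | intermediate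
23 | (2S)-5,7-dihydroxy-6-[(2S)-5-methyl-2-(prop-1-en-2-yl)hex-4-en-1-yl]-2-(2,4,6-trihydroxyphenyl)-2,3-dihydro-4H-chromen-4-one | C=C(C)[C@@H](CC=C(C)C)Cc1c(O)cc2c(c1O)C(=O)C[C@@H](c1c(O)cc(O)cc1O)O2 | target

Total step count: 15. Longest linear sequence: 12 steps (3 → 23 through steps 2, 3, 4, 5, 6, 9, 10, 11, 12, 13, 14, 15).

Steps most likely to fail:

Step 11: C-attack of formaldehyde at the hindered, fully substituted C2 may be slow and reversible (retro-aldol), while O-addition and autoxidation of the enol consume 16. The fallback sets out from 16. The enol is trapped as the tert-butyldimethylsilyl enol ether, the 3-silyloxybenzofuran F1 (TBSOTf, Et3N, CH2Cl2). A Lewis acid-catalysed Mukaiyama-type hydroxymethylation with aqueous formaldehyde (Sc(OTf)3 cat., THF/H2O) is then irreversible and comes back to the route at 17.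

Step 13: the primary radical may be reduced before it rearranges, the B-ring aryl may shift instead of the acyl group, the aryloxy radical may be expelled, or the neopentyl-type iodide may not form cleanly in step 12. The fallback sets out from 16. C-alkylation with allyl bromoacetate (K2CO3, acetone) should give the allyl ester F2. Removal of the allyl group (Pd(PPh3)4, morpholine) should give the acid F3, which is converted into the N-acyloxyphthalimide F4 (N-hydroxyphthalimide, DIC). Visible-light photoredox decarboxylation ([Ru(bpy)3]Cl2, Hantzsch ester, blue light) generates the same CH2 radical with only a weak hydrogen donor present, so the 1,2-acyl shift has no fast competitor. The sequence comes back at 21.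

Step 14: the rate difference between the C2 epimers may be too small at the hindered 5-alkoxy ketone, and at best half of 21 is used. The fallback sets out from 21. Soft enolisation gives the trimethylsilyl enol ether F5 (TMSOTf, Et3N, CH2Cl2). Saegusa–Ito dehydrogenation (Pd(OAc)2, MeCN) should give the flavone F6. Enantioselective copper hydride conjugate reduction (Cu(OAc)2, DTBM-SEGPHOS, silane, t-BuOH), with the ligand antipode that delivers the 2S product, then sets C2 from all of the material and comes back at 22.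

Further compounds
F1 | step 11 | tert-butyl(dimethyl){[4,6-bis(methoxymethoxy)-5-[(2S)-5-methyl-2-(prop-1-en-2-yl)hex-4-en-1-yl]-2-[2,4,6-tris(methoxymethoxy)phenyl]-1-benzofuran-3-yl]oxy}silane | C=C(C)[C@@H](CC=C(C)C)Cc1c(OCOC)cc2oc(-c3c(OCOC)cc(OCOC)cc3OCOC)c(O[Si](C)(C)C(C)(C)C)c2c1OCOC
F2 | step 13 | prop-2-en-1-yl 2-{4,6-bis(methoxymethoxy)-5-[(2S)-5-methyl-2-(prop-1-en-2-yl)hex-4-en-1-yl]-3-oxo-2-[2,4,6-tris(methoxymethoxy)phenyl]-2,3-dihydro-1-benzofuran-2-yl}acetate, both C2 epimers | C=C(C)[C@@H](CC=C(C)C)Cc1c(OCOC)cc2c(c1OCOC)C(=O)C(CC(=O)OCC=C)(c1c(OCOC)cc(OCOC)cc1OCOC)O2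
F3 | step 13 | 2-{4,6-bis(methoxymethoxy)-5-[(2S)-5-methyl-2-(prop-1-en-2-yl)hex-4-en-1-yl]-3-oxo-2-[2,4,6-tris(methoxymethoxy)phenyl]-2,3-dihydro-1-benzofuran-2-yl}acetic acid, both C2 epimers | C=C(C)[C@@H](CC=C(C)C)Cc1c(OCOC)cc2c(c1OCOC)C(=O)C(CC(=O)O)(c1c(OCOC)cc(OCOC)cc1OCOC)O2
F4 | step 13 | 1,3-dioxoisoindolin-2-yl ester of acid F3, both C2 epimers | C=C(C)[C@@H](CC=C(C)C)Cc1c(OCOC)cc2c(c1OCOC)C(=O)C(CC(=O)ON1C(=O)c3ccccc3C1=O)(c1c(OCOC)cc(OCOC)cc1OCOC)O2
F5 | step 14 | {[5,7-bis(methoxymethoxy)-6-[(2S)-5-methyl-2-(prop-1-en-2-yl)hex-4-en-1-yl]-2-[2,4,6-tris(methoxymethoxy)phenyl]-2H-chromen-4-yl]oxy}trimethylsilane, both C2 epimers | C=C(C)[C@@H](CC=C(C)C)Cc1c(OCOC)cc2c(c1OCOC)C(O[Si](C)(C)C)=CC(c1c(OCOC)cc(OCOC)cc1OCOC)O2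
F6 | step 14 | 5,7-bis(methoxymethoxy)-6-[(2S)-5-methyl-2-(prop-1-en-2-yl)hex-4-en-1-yl]-2-[2,4,6-tris(methoxymethoxy)phenyl]-4H-chromen-4-one | C=C(C)[C@@H](CC=C(C)C)Cc1c(OCOC)cc2c(c1OCOC)C(=O)C=C(c1c(OCOC)cc(OCOC)cc1OCOC)O2
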